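Q does not wait. Once mixed with J and D it falls to X with a first-order time constant of 0.980 min, and meanwhile J and D must first make the J.D that it can join.

    J + D → J.D (k1 = 0.27 M⁻¹ s⁻¹)
    Q + J.D → Q.J.D (k2 = 0.75 M⁻¹ s⁻¹)
    J + Q → J.Q (k3 = 0.045 M⁻¹ s⁻¹)
    Q.J.D ⇌ G (K4 = 0.31, k4 = 0.021 s⁻¹)
    Q → X (k5 = 0.017 s⁻¹)

| flask | J | D | Q | time | remark |
|---|---|---|---|---|---|
| zeta | 0.10 M | 0.120 M | 0.150 M | 1.5 min | everything together in a closed stirred flask, run for 1.5 min |
| delta | 0.10 M | 0.120 M | 0.150 M |  | one stirred flow tank at steady state, fed with the mixture as stated, mean residence time 1.5 min |
| eta | 0.10 M | 0.120 M (fed, over 1.20 min) | 0.150 M | 1.5 min | a stirred flask in which D is dosed at a steady rate over 1.20 min without added volume, worked up at 1.5 min |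
| alpha | 0.10 M | 0.120 M | 0.150 M |  | one stirred flow tank at steady state, fed with the mixture as stated, mean residence time 7.50 min |

* the set-up with the highest amount of Q.J.D at the outlet or at the end, in percent of the J put in ("none" if the first two lie within 2 percentage points) (zeta / delta / eta / alpha / none)
* amount of Q.J.D at the outlet or at the end, in percent of the J put in, zeta
* amount of Q.J.D at the outlet or at the end, in percent of the J put in, delta
* amount of Q.J.D at the outlet or at the end, in percent of the J put in, eta
* amount of Q.J.D at the outlet or at the end, in percent of the J put in, alpha

- the stated concentrations are those of everything mixed, before any reaction; amounts are the same in each set-up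
- the feed brings no volume worth counting
- run time (zeta): 1.5 min

A colleague and I dispute which set-up wins, but we share one tool. At a steady level of J.D, the capture of Q by J.D is pseudo-first-order in Q, so there is a concentration of J.D at which capture takes Q as fast as decay to X does. That concentration, the decay constant over the capture constant, is 0.0227 M, and we call it the break-even level. A Q molecule is then captured with the share J.D/(J.D + level). We also treat G as a correction: Q.J.D and G exchange with a time constant of 0.188 min, shorter than the 1.5 min run, so we reckon them as one pair of which 76.3% stands as Q.J.D.

My colleague holds the batch view: in zeta, D turns J with a time constant of 0.514 min, shorter than that of Q, so the closed flask should win.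

I hold the tank view, because the 7.50 min of alpha is longer than the life of Q and fresh Q keeps arriving. Outflow also removes Q, which widens the level to 0.0256 M. Counting the whole of J as turned to J.D, and setting the pair equal to the Q fed times its capture share, with J.D as the J fed minus the pair, I get a pair of 0.0746 M. That is half of the Q fed, and it gives a ceiling of 57.0%. That figure is a ceiling and not an estimate, so my reckoning stops there without naming a winner.

The forecast sides with the tank: it names alpha the winner, because the long tank “gives J.D time to form and capture what Q is fed”, and it gives 40.5% for zeta, 32.7% for delta, 23% for eta and 47.5% for alpha, the last below my ceiling.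

The simulation gives 40.6% for zeta, 32.9% for delta, 23.0% for eta and 47.4% for alpha, so the winner is alpha. The batch view keeps the set-ups of 1.5 min, where zeta stands above delta and eta.

Read with the share above, the 47.4% of alpha is a pair of 0.0621 M, which is 41.4% of the Q fed, and that capture share corresponds to 0.0181 M of J.D in the alpha tank, below the widened level. In eta, the J.D standing at the end is 27.0% of the J charged, or 0.0270 M, which puts capture at 1.19 times the rate of decay for each Q, and Q.J.D goes from 23.0% there to 26.9% at 15.0 min.

(The numbers of this flask stand for no real mixture, and the outcome is calculated.)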